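Ochre, stopped at 1.5 h, cannot overtake violet, left for 6.0 h, on one and the same line of target against time. So turn the question round and ask what the numbers would have to show for the opposite answer.

| flask | starting material | second substrate | enzyme | remark | time |
|---|---|---|---|---|---|
| north-east | 0.040 M | 1 equiv | 0.031 mol% | run made earlier |  |
| east | 0.067 M | 1 equiv | 0.031 mol% | run made earlier |  |
| ochre | 0.030 M | 1.00 equiv | 0.031 mol% |  | 1.5 h |
| violet | 0.043 M | 1.00 equiv | 0.031 mol% |  | 6.0 h |

- north-east (time / h: target / %): 0.250: 8.4; 0.667: 23.9; 1.33: 48.0; 2.00: 70.5; 2.50: 82.6; 3.00: 87.7; 4.00: 88.6
- east (time / h: target / %): 0.333: 12.0; 0.500: 17.7; 0.833: 29.7; 1.33: 49.2; 2.00: 72.7; 3.00: 84.1; 4.00: 84.6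

(each reading ± 0.5 percentage points)

1. the winner by amount of target, in percent of the starting material charged; "neither" if no more than 2 percentage points parts them (ochre / violet / neither)
2. how much target is there at the end, in percent of the starting material charged: ochre
3. how much target is there at the end, in percent of the starting material charged: violet

- where the amount of starting material changes, what is given in equivalents or mol% on it follows

Ochre would need a much steeper line, or violet would have to lose target after stopping. Test the line first. Divide the target at 2.00 h by that time to get the fraction of the charge made per hour: north-east gives 0.352 h⁻¹ and east gives 0.364 h⁻¹, although east is 1.68 times as concentrated. Take binding as fast beside this line: the enzyme then works at a nearly steady rate, and at a fixed loading the fraction per hour stays nearly the same, which is zero-order behaviour. Take the north-east line, the lower one, because ochre is more dilute than either run. It would cross the whole charge in 2.84 h; call this the clearing time.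

Ochre stops at 0.529 of its clearing time, so I reckon 52.9% of the charge as target. Violet runs for twice its clearing time, and both earlier runs barely rise at the end: north-east goes from 87.7% to 88.6%, east from 84.1% to 84.6%. Ochre, as I reckon it, stands 36 percentage points below that last north-east reading, far outside the margin of 2 points.

The forecast names violet, with ochre at 53% and violet at 88%, and says “Ochre stops at 1.5 h, still on the line”.

The flask gives violet, with ochre at 52.2% and violet at 88.6%.

    starting material + enzyme ⇌ complex A (K = 167 M⁻¹, k = 14600 M⁻¹ min⁻¹)
    complex A → enzyme + target (k = 49.8 min⁻¹)
    second substrate + enzyme ⇌ complex B (K = 190 M⁻¹, k = 32300 M⁻¹ min⁻¹)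
    complex B → enzyme + second product (k = 48.1 min⁻¹)
    starting material + target → side product (k = 0.0568 M⁻¹ min⁻¹)
    enzyme + target → spent catalyst (k = 0.0183 M⁻¹ min⁻¹)
    second substrate ⇌ dormant form (K = 1.60, k = 0.00395 min⁻¹)

In violet, the forward binding of starting material to enzyme, with the charges held, has a half-life of 0.059 h, which is 48.1 times shorter than the clearing time. By 3.00 h, just past the clearing time, that step has 99.0% of its turnover up to 6.0 h behind it. Now take violet with 0.053 mol% of enzyme: with the line going with the loading, the clearing time becomes 1.66 h, well inside 6.0 h. That flask ends with 0% starting material and 92.7% target.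

The runs come from a simulation on assumed constants; the scatter is artificial.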